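## The problem

The target is a (3R)-isoflavan. A dihydropyran (ring C) is fused to ring A, which carries 5-OMe, 7-OH and 8-CHO, and C3 bears ring B. In ring B the 2'-oxygen and C3' are bridged by a 2,2-dimethyl-2H-pyran (ring D), and the 4'-hydroxyl is free.

The skeleton needs three carbon–carbon bonds to arenes (C4–C4a, C3–C1', C3'–olefinic carbon of ring D) and two aryl ether bonds (O1–C2, O2'–CMe2). Both arenes are tri-oxygenated and electron rich, so electrophilic substitution would be hard to steer between C6 and C8/C4a on ring A and between C3' and C5' on ring B.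

C3 is the only stereocentre, a benzylic methine between two methylene groups. Nothing in the molecule can relay chirality to it, so it must be set by reagent control. With no adjacent carbonyl it should be configurationally stable once made, but it cannot be corrected later.

The ring D styrenic alkene and its allylic ether rule out hydrogenolysis, strong acid and late electrophilic chemistry. The electron-rich ortho-hydroxy aldehyde is open to hydride reduction and to Dakin oxidation. Ring A has the symmetric phloroglucinaldehyde pattern, so the two oxygens flanking the formyl group (O1 and O7) must be told apart.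

The enabling feature is the ortho pattern of two oxygens. O1 on C8a has C8 (formyl) and C4a as ortho carbons; the 2'-oxygen has C1' (bearing C3) and C3'. Each oxygen has exactly one open ortho carbon, and it is the carbon that must gain a carbon substituent. Both bonds can therefore be delivered from oxygen by [3,3] sigmatropic shifts.

## Retrosynthesis

**18 to 17 (unmasking).** Target 18 is traced to isoflavan 17, in which both phenols are MOM ethers and the aldehyde is a dioxolane. Only C–O acetal bonds are cut, and all three masks fall to one mild acid treatment. Benzyl ethers are excluded because hydrogenolysis would saturate ring D.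

**17 to 16 (O1–C2).** Cutting O1–C2 gives phenol-alcohol 16. The neighbouring cuts are poorer: O1–C8a would need an aryl halide and a metal-mediated etherification, and C4–C4a would need a Friedel–Crafts closure on a ring with a competing position. The forward reaction is a Mitsunobu closure at a primary carbon, and C3 is not at the reacting centre.

**16 to 14 via 15 (the stereocentre).** The C2 hydroxyl and the C3–H bond are removed to give the achiral 1,1-disubstituted alkene 14. An anti-Markovnikov, face-selective hydroboration with a chiral CoCl2-derived catalyst, then oxidation of boronate 15, must set C3. Hydrogenating an isoflav-3-ene was rejected because the ring D alkene would compete. The forward step must leave the hindered ring D alkene alone.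

**14 to 13 to 12 (masking).** The dioxolane and the aryl acetate are there only to carry the aldehyde and the O1 phenol through hydride and alkaline peroxide. The acetate is chosen because the oxidative work-up of the hydroboration removes it. Their removal leads back to salicylaldehyde 12.

**12 to 10 via 11 (key disconnection).** C4–C4a is cut, and in ring D the C3'–CH= bond and the O2'–CMe2 bond are cut. Both sets of bonds are traced to ethers on O1 and O2': a 2-arylallyl ether and a 1,1-dimethylpropargyl ether in bis-ether 10. Friedel–Crafts allylation or chromenylation of the free arenes would face the regiochemical problems named above. Cross-coupling would need halogenated, fully substituted arenes. Precursor 10 has no carbon–carbon bond between the fragments and no ring D. The forward reaction must be ortho-selective twice, which the blocked positions C8 and C1' ensure.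

**10 to 3 + 9 (fragment union).** The aryl–O–CH2 bond is cut to give phenol 3 and allylic alcohol 9, joined by Mitsunobu etherification. This CH2 becomes the alkene terminus after the rearrangement and later C2, so the O1–C2 bond is made, broken and re-made.

**9 to 8 to 7 (allylic alcohol).** The allylic C–O bond is cut (allylic oxidation of isopropenyl arene 8), then the C=CH2 bond (Wittig methylenation of ketone 7). The acetyl group of the starting acetophenone thus supplies C3 and both of its methylene neighbours.

**7 to 5 + 6, and 5 to 4 (ring B ethers).** The O2'–CMe2 bond is cut to give chelated phenol 5 and chloride 6. The MOM ether of 5 goes back to 2,4-dihydroxyacetophenone 4, where the chelated 2-hydroxyl is left untouched by mild alkylation.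

**3 to 2 to 1 (ring A).** The MOM and methyl ethers are cut back to 2,4,6-trihydroxybenzaldehyde 1. The para hydroxyl is methylated first because it is the most acidic and is not chelated. One of the two equivalent ortho hydroxyls is then capped, the other staying locked to the formyl group.

## Roads not taken

**Alternative 1:** The cut is C3–C1' together with a temporary C4–O2' bond, through a pterocarpan. In the forward step Pd(OAc)2, Ag2CO3 and a chiral bisphosphine would join 5,7-dimethoxy-2H-chromene A1 and 2-iodo-5-(methoxymethoxy)phenol A2. The aryl group adds to C3 and the phenol oxygen to C4, giving the cis-fused (6aR,11aR)-pterocarpan A3.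

- Merits: two simple partners, high convergence, and the C3 configuration is set in the same step as the C3–C1' bond. Hydrogenolysis of the benzylic C–O bond of A3 would give the 3R series. In this respect it is better than the chosen plan, which sets C3 in a separate step.
- Weak points: the hydrogenolysis must come before any ring D alkene exists, so ring D has to be built afterwards on the freed 2'-oxygen. Ring A of A3 lacks the formyl group and has a 7-methyl ether. A late formylation must then choose C8 over C6, and a selective 7-O-demethylation is needed. Enantiocontrol in oxyarylations of electron-rich chromenes is not assured, and a stoichiometric silver salt is needed.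
- Comparison: the chosen plan has every substituent of both rings in place before the key step and needs no late arene substitution.

**Alternative 2:** The cut is C3–C1' and C4–C4a around a two-carbon boron unit. The ate complex from 4,4,5,5-tetramethyl-2-vinyl-1,3,2-dioxaborolane A4 and the aryllithium made from 8-bromo-2,2-dimethyl-5-(triisopropylsilyloxy)-2H-chromene A5 would react with 2,4-dimethoxy-6-(methoxymethoxy)phenyl trifluoromethanesulfonate A6 under Pd(OAc)2 and a chiral ferrocenyl bisphosphine, giving secondary boronate A7.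

- Merits: two carbon–carbon bonds and the stereocentre in one catalytic step, in a reaction class known for high enantioselectivity. On stereocontrol it is likely the strongest of the four plans.
- Weak points: A6 is a di-ortho-substituted, electron-rich triflate, which slows oxidative addition and reductive elimination. A7 lacks C2, so a one-carbon homologation, oxidation, selective unmasking of O1 and ring closure must follow. Ring A again has no formyl group and a 7-methyl ether, so the late formylation and demethylation return.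
- Comparison: the chosen plan has a shorter, more predictable path from its key step and a fully substituted ring A. Against that it has a less proven enantioselective step on a hindered alkene.

**Alternative 3:** The cut is O1–C2 and C3–C4, a [4+2] construction of ring C. An ortho-quinone methide released from tert-butyl 2-(hydroxymethyl)-3,5-dimethoxyphenyl carbonate A8 with t-BuMgCl would add to the (E)-enol ether A9, which carries a trans-2-phenylcyclohexyl auxiliary. The product is the 2,3-trans 2-alkoxyisoflavan acetal A10 with the 3R configuration.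

- Merits: ring C and C3 in one low-temperature step, with diastereocontrol from a recoverable auxiliary. It is the most direct route to ring C, and ring D is already present.
- Weak points: the auxiliary is stoichiometric and A9 must be made as a single alkene isomer. The C2 alkoxy group of A10 must then be removed by Lewis acid and silane, in the presence of the acid-sensitive ring D. Ring A again needs late formylation at C8 and selective 7-O-demethylation.
- Comparison: the chosen plan needs more protecting-group steps and a separate ring C closure. It avoids Lewis acid treatment of the chromene and all late electrophilic substitution on ring A.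

Key step: step 8

Assumption: the sense of induction of the chiral (IPO)CoCl2 catalyst in step 11 is taken from simple α-alkylstyrenes. The ligand antipode is the one that gives the 3R configuration; both antipodes are equally accessible.

## Steps

Step 1
Reactants: 1 2,4,6-trihydroxybenzaldehyde
Product: 2 2,6-dihydroxy-4-methoxybenzaldehyde
Conditions: Me2SO4 (1.0 equiv), K2CO3 (1.0 equiv), acetone, 0 °C to rt
Reagents that add atoms: dimethyl sulfate, COS(=O)(=O)OC
Why: Williamson O-methylation; the 4-hydroxyl is the most acidic and the only one not chelated to the formyl group, so one equivalent of a mild base and electrophile should alkylate it preferentially.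

Step 2
Reactants: 2 2,6-dihydroxy-4-methoxybenzaldehyde
Product: 3 2-hydroxy-4-methoxy-6-(methoxymethoxy)benzaldehyde
Conditions: MOMCl (1.05 equiv), i-Pr2NEt, CH2Cl2, 0 °C to rt
Reagents that add atoms: chloromethyl methyl ether, COCCl
Why: Acetal-type O-alkylation of a phenol; after the first of the two equivalent hydroxyls is capped the other is locked in a hydrogen bond to the formyl group, so mono-protection should be clean.

Step 3
Reactants: 4 1-(2,4-dihydroxyphenyl)ethan-1-one
Product: 5 1-[2-hydroxy-4-(methoxymethoxy)phenyl]ethan-1-one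
Conditions: MOMCl, K2CO3, acetone, rt
Reagents that add atoms: chloromethyl methyl ether, COCCl
Why: Selective O-alkylation of the non-chelated 4-hydroxyl of a 2,4-dihydroxyaryl ketone; the 2-hydroxyl stays hydrogen-bonded to the ketone and is left free for the next step.

Step 4
Reactants: 5 1-[2-hydroxy-4-(methoxymethoxy)phenyl]ethan-1-one; 6 3-chloro-3-methylbut-1-yne
Product: 7 1-{4-(methoxymethoxy)-2-[(2-methylbut-3-yn-2-yl)oxy]phenyl}ethan-1-one
Conditions: DBU, CuCl2·2H2O (cat.), MeCN, 0 °C to rt
Reagents that add atoms: none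
Why: Copper-catalysed O-propargylation of a phenol with a tertiary propargylic chloride; DBU deprotonates the chelated phenol and the copper acetylide-derived electrophile is captured at oxygen, a standard entry to aryl 1,1-dimethylpropargyl ethers.

Step 5
Reactants: 7 1-{4-(methoxymethoxy)-2-[(2-methylbut-3-yn-2-yl)oxy]phenyl}ethan-1-one
Product: 8 4-(methoxymethoxy)-2-[(2-methylbut-3-yn-2-yl)oxy]-1-(prop-1-en-2-yl)benzene
Conditions: Ph3PCH3Br, KOt-Bu, THF, 0 °C to rt
Reagents that add atoms: methyltriphenylphosphonium bromide, C[P+](c1ccccc1)(c1ccccc1)c1ccccc1.[Br-]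
Why: Wittig methylenation of an aryl methyl ketone; the non-stabilised ylide is not basic enough to be consumed by the terminal alkyne, and the propargyl ether is inert at room temperature.

Step 6
Reactants: 8 4-(methoxymethoxy)-2-[(2-methylbut-3-yn-2-yl)oxy]-1-(prop-1-en-2-yl)benzene
Product: 9 2-{4-(methoxymethoxy)-2-[(2-methylbut-3-yn-2-yl)oxy]phenyl}prop-2-en-1-ol
Conditions: SeO2 (cat.), t-BuOOH, CH2Cl2, rt
Reagents that add atoms: tert-butyl hydroperoxide, CC(C)(C)OO; selenium dioxide (oxygen carrier), O=[Se]=O
Why: Riley allylic oxidation (ene reaction, then [2,3] shift) of an α-methylstyrene; the methyl group is the only allylic C–H position, and the propargylic carbon is quaternary, so the 2-arylallyl alcohol should be the main product.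

Step 7
Reactants: 3 2-hydroxy-4-methoxy-6-(methoxymethoxy)benzaldehyde; 9 2-{4-(methoxymethoxy)-2-[(2-methylbut-3-yn-2-yl)oxy]phenyl}prop-2-en-1-ol
Product: 10 4-methoxy-6-(methoxymethoxy)-2-[(2-{4-(methoxymethoxy)-2-[(2-methylbut-3-yn-2-yl)oxy]phenyl}prop-2-en-1-yl)oxy]benzaldehyde
Conditions: PPh3, DIAD, THF, 0 °C to rt
Reagents that add atoms: none
Why: Mitsunobu etherification of an acidic, formyl-chelated phenol with a primary allylic alcohol; direct and allylic substitution give the same ether because the allyl unit is symmetric about its 2-aryl carbon.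

Step 8
Reactants: 10 4-methoxy-6-(methoxymethoxy)-2-[(2-{4-(methoxymethoxy)-2-[(2-methylbut-3-yn-2-yl)oxy]phenyl}prop-2-en-1-yl)oxy]benzaldehyde
Product: 12 2-hydroxy-4-methoxy-6-(methoxymethoxy)-3-{2-[5-(methoxymethoxy)-2,2-dimethyl-2H-chromen-8-yl]prop-2-en-1-yl}benzaldehyde, via chromene allyl ether 11 (not isolated)
Conditions: PhNEt2 (degassed), 190 °C, sealed tube
Reagents that add atoms: none
Why: On ring B the aryl 1,1-dimethylpropargyl ether should undergo the lower-barrier [3,3] shift first: the alkyne terminus bonds to C3', the only open ortho carbon of the 2'-oxygen because C1' carries the side chain, giving an allenyl cyclohexadienone. This enolises, passes by a 1,5-hydrogen shift to an ortho-quinone methide-type dienone, and closes ring D by a thermally allowed oxa-6π electrocyclisation that forms the O–CMe2 bond, which accounts for intermediate 11. The aryl 2-arylallyl ether on ring A then rearranges through a chair [3,3] transition state that joins the allyl terminus to C4a (the C4–C4a bond), the only open ortho carbon of O1 because C8 carries the formyl group; tautomerisation restores the phenol, which is held by a hydrogen bond to the aldehyde. The closest known reactions are the aromatic Claisen rearrangement of aryl 2-arylallyl ethers and the thermal rearrangement of aryl 1,1-dimethylpropargyl ethers to 2,2-dimethyl-2H-chromenes, here run in one operation. No stereocentre is created. The only selectivity needed is ortho regioselectivity, secured by the formyl group at C8 and the substituent at C1'; the para positions should stay untouched while an ortho site is open. The weakly basic solvent buffers the medium so that the new phenol is not driven to add across the electron-rich styrene.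

Step 9
Reactants: 12 2-hydroxy-4-methoxy-6-(methoxymethoxy)-3-{2-[5-(methoxymethoxy)-2,2-dimethyl-2H-chromen-8-yl]prop-2-en-1-yl}benzaldehyde
Product: 13 2-formyl-5-methoxy-3-(methoxymethoxy)-6-{2-[5-(methoxymethoxy)-2,2-dimethyl-2H-chromen-8-yl]prop-2-en-1-yl}phenyl acetate
Conditions: Ac2O, Et3N, DMAP (cat.), CH2Cl2, rt
Reagents that add atoms: acetic anhydride, CC(=O)OC(C)=O
Why: DMAP-catalysed O-acylation under basic conditions; the acetate removes the internal nucleophile next to the acid-sensitive styrene, frees the aldehyde from its hydrogen bond for acetalisation, and keeps a protic phenol out of the hydroboration.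

Step 10
Reactants: 13 2-formyl-5-methoxy-3-(methoxymethoxy)-6-{2-[5-(methoxymethoxy)-2,2-dimethyl-2H-chromen-8-yl]prop-2-en-1-yl}phenyl acetate
Product: 14 2-(1,3-dioxolan-2-yl)-5-methoxy-3-(methoxymethoxy)-6-{2-[5-(methoxymethoxy)-2,2-dimethyl-2H-chromen-8-yl]prop-2-en-1-yl}phenyl acetate
Conditions: TMSOCH2CH2OTMS, TMSOTf (cat.), CH2Cl2, −78 to −20 °C; pyridine quench
Reagents that add atoms: 1,2-bis(trimethylsilyloxy)ethane, C[Si](C)(C)OCCO[Si](C)(C)C
Why: Noyori acetalisation under aprotic, low-temperature conditions; the strongly donor-stabilised oxocarbenium ion of this aldehyde should form readily, while the absence of protic acid spares the MOM ethers, the styrene and ring D.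

Step 11
Reactants: 14 2-(1,3-dioxolan-2-yl)-5-methoxy-3-(methoxymethoxy)-6-{2-[5-(methoxymethoxy)-2,2-dimethyl-2H-chromen-8-yl]prop-2-en-1-yl}phenyl acetate
Product: 16 (2R)-3-[3-(1,3-dioxolan-2-yl)-2-hydroxy-6-methoxy-4-(methoxymethoxy)phenyl]-2-[5-(methoxymethoxy)-2,2-dimethyl-2H-chromen-8-yl]propan-1-ol, via pinacol boronate 15 (not isolated)
Conditions: HBpin, (IPO)CoCl2 (cat., IPO = enantiopure iminopyridine–oxazoline ligand), NaBHEt3 (cat.), THF, rt; then NaOH, H2O2, THF/H2O, 0 °C to rt
Reagents that add atoms: hydrogen peroxide, OO; pinacolborane, [H]B1OC(C)(C)C(C)(C)O1 (its boron and pinacolate stay only in 15)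
Why: Catalytic asymmetric anti-Markovnikov hydroboration of a 1,1-disubstituted aryl alkene, a known use of this catalyst class: hydrogen goes to C3 and boron to the terminal carbon, and the chiral ligand on cobalt tells the alkene faces apart by the difference between the ring B aryl group and the benzylic CH2 substituent, setting C3 as R. The internal ring D alkene next to a quaternary carbon is too hindered to compete, and the dioxolane shields the aldehyde from hydride and from Dakin oxidation. Alkaline peroxide then oxidises C–B to C–OH without touching C3 and saponifies the aryl acetate.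

Step 12
Reactants: 16 (2R)-3-[3-(1,3-dioxolan-2-yl)-2-hydroxy-6-methoxy-4-(methoxymethoxy)phenyl]-2-[5-(methoxymethoxy)-2,2-dimethyl-2H-chromen-8-yl]propan-1-ol
Product: 17 (3R)-8-(1,3-dioxolan-2-yl)-5-methoxy-7-(methoxymethoxy)-3-[5-(methoxymethoxy)-2,2-dimethyl-2H-chromen-8-yl]-3,4-dihydro-2H-chromene
Conditions: PPh3, DIAD, THF, 0 °C to rt
Reagents that add atoms: none
Why: Intramolecular Mitsunobu etherification; the only free phenol displaces the activated primary alcohol in a 6-exo-tet closure of ring C, and the stereocentre at C3 is not at the reacting carbon and is unchanged.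

Step 13
Reactants: 17 (3R)-8-(1,3-dioxolan-2-yl)-5-methoxy-7-(methoxymethoxy)-3-[5-(methoxymethoxy)-2,2-dimethyl-2H-chromen-8-yl]-3,4-dihydro-2H-chromene
Product: 18 (3R)-7-hydroxy-3-(5-hydroxy-2,2-dimethyl-2H-chromen-8-yl)-5-methoxy-3,4-dihydro-2H-chromene-8-carbaldehyde
Conditions: 3 M HCl (aq), MeOH/THF, 40 °C
Reagents that add atoms: water, O
Why: Acid-catalysed acetal hydrolysis and methanolysis; the electron-rich dioxolane and both phenolic MOM ethers should cleave under dilute acid that 2,2-dimethyl-2H-chromenes tolerate, and C3 has no pathway for epimerisation.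

## Compound list

1 | 2,4,6-trihydroxybenzaldehyde | O=Cc1c(O)cc(O)cc1O | starting material
2 | 2,6-dihydroxy-4-methoxybenzaldehyde | COc1cc(O)c(C=O)c(O)c1 | intermediate
3 | 2-hydroxy-4-methoxy-6-(methoxymethoxy)benzaldehyde | COCOc1cc(OC)cc(O)c1C=O | intermediate
4 | 1-(2,4-dihydroxyphenyl)ethan-1-one | CC(=O)c1ccc(O)cc1O | starting material
5 | 1-[2-hydroxy-4-(methoxymethoxy)phenyl]ethan-1-one | COCOc1ccc(C(C)=O)c(O)c1 | intermediate
6 | 3-chloro-3-methylbut-1-yne | CC(C)(Cl)C#C | starting material
7 | 1-{4-(methoxymethoxy)-2-[(2-methylbut-3-yn-2-yl)oxy]phenyl}ethan-1-one | COCOc1ccc(C(C)=O)c(OC(C)(C)C#C)c1 | intermediate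
8 | 4-(methoxymethoxy)-2-[(2-methylbut-3-yn-2-yl)oxy]-1-(prop-1-en-2-yl)benzene | COCOc1ccc(C(C)=C)c(OC(C)(C)C#C)c1 | intermediate
9 | 2-{4-(methoxymethoxy)-2-[(2-methylbut-3-yn-2-yl)oxy]phenyl}prop-2-en-1-ol | COCOc1ccc(C(=C)CO)c(OC(C)(C)C#C)c1 | intermediate
10 | 4-methoxy-6-(methoxymethoxy)-2-[(2-{4-(methoxymethoxy)-2-[(2-methylbut-3-yn-2-yl)oxy]phenyl}prop-2-en-1-yl)oxy]benzaldehyde | COc1cc(OCOC)c(C=O)c(OCC(=C)c2ccc(OCOC)cc2OC(C)(C)C#C)c1 | intermediate
11 | 4-methoxy-6-(methoxymethoxy)-2-({2-[5-(methoxymethoxy)-2,2-dimethyl-2H-chromen-8-yl]prop-2-en-1-yl}oxy)benzaldehyde | COc1cc(OCOC)c(C=O)c(OCC(=C)c2ccc(OCOC)c3c2OC(C)(C)C=C3)c1 | intermediate (not isolated)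
12 | 2-hydroxy-4-methoxy-6-(methoxymethoxy)-3-{2-[5-(methoxymethoxy)-2,2-dimethyl-2H-chromen-8-yl]prop-2-en-1-yl}benzaldehyde | COc1cc(OCOC)c(C=O)c(O)c1CC(=C)c1ccc(OCOC)c2c1OC(C)(C)C=C2 | intermediate
13 | 2-formyl-5-methoxy-3-(methoxymethoxy)-6-{2-[5-(methoxymethoxy)-2,2-dimethyl-2H-chromen-8-yl]prop-2-en-1-yl}phenyl acetate | COc1cc(OCOC)c(C=O)c(OC(C)=O)c1CC(=C)c1ccc(OCOC)c2c1OC(C)(C)C=C2 | intermediate
14 | 2-(1,3-dioxolan-2-yl)-5-methoxy-3-(methoxymethoxy)-6-{2-[5-(methoxymethoxy)-2,2-dimethyl-2H-chromen-8-yl]prop-2-en-1-yl}phenyl acetate | COc1cc(OCOC)c(C2OCCO2)c(OC(C)=O)c1CC(=C)c1ccc(OCOC)c2c1OC(C)(C)C=C2 | intermediate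
15 | 2-(1,3-dioxolan-2-yl)-5-methoxy-3-(methoxymethoxy)-6-{(2R)-2-[5-(methoxymethoxy)-2,2-dimethyl-2H-chromen-8-yl]-3-(4,4,5,5-tetramethyl-1,3,2-dioxaborolan-2-yl)propyl}phenyl acetate | COc1cc(OCOC)c(C2OCCO2)c(OC(C)=O)c1C[C@H](c1ccc(OCOC)c2c1OC(C)(C)C=C2)CB1OC(C)(C)C(C)(C)O1 | intermediate (not isolated)
16 | (2R)-3-[3-(1,3-dioxolan-2-yl)-2-hydroxy-6-methoxy-4-(methoxymethoxy)phenyl]-2-[5-(methoxymethoxy)-2,2-dimethyl-2H-chromen-8-yl]propan-1-ol | COc1cc(OCOC)c(C2OCCO2)c(O)c1C[C@H](c1ccc(OCOC)c2c1OC(C)(C)C=C2)CO | intermediate
17 | (3R)-8-(1,3-dioxolan-2-yl)-5-methoxy-7-(methoxymethoxy)-3-[5-(methoxymethoxy)-2,2-dimethyl-2H-chromen-8-yl]-3,4-dihydro-2H-chromene | COc1cc(OCOC)c(C3OCCO3)c2c1C[C@H](c1ccc(OCOC)c3c1OC(C)(C)C=C3)CO2 | intermediate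
18 | (3R)-7-hydroxy-3-(5-hydroxy-2,2-dimethyl-2H-chromen-8-yl)-5-methoxy-3,4-dihydro-2H-chromene-8-carbaldehyde | COc1cc(O)c(C=O)c2c1C[C@H](c1ccc(O)c3c1OC(C)(C)C=C3)CO2 | target

## Step count and risk

Total step count: 13. Longest linear sequence: 11 steps (steps 3 to 13, from 4); the ring A branch (steps 1 and 2) joins at step 7.

**Step 8 (key step).** The two rearrangements have different thermal thresholds. During the long heating needed for the ring A shift, the allenyl and quinone methide intermediates of the ring B shift may be intercepted by the allyl ether, or the new phenol may add in the Markovnikov sense across the electron-rich styrene. The fallback separates the two events and sets out from 7.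
- Heating 7 in xylene at about 140 °C should bring about the propargyl ether rearrangement alone and give 1-[5-(methoxymethoxy)-2,2-dimethyl-2H-chromen-8-yl]ethan-1-one F1.
- Wittig methylenation gives 5-(methoxymethoxy)-2,2-dimethyl-8-(prop-1-en-2-yl)-2H-chromene F2.
- SeO2/t-BuOOH oxidation gives 2-[5-(methoxymethoxy)-2,2-dimethyl-2H-chromen-8-yl]prop-2-en-1-ol F3.
- Mitsunobu coupling of F3 with 3 comes back to the route at 11. Compound 11 is then isolated and put through a single aromatic Claisen rearrangement to 12.

**Step 11.** The bulky ring B aryl group and the hexasubstituted benzyl group may be poorly told apart by the catalyst. Insertion at this hindered alkene may be slow, and the aryl acetate may be reduced in part. The fallback gives up catalytic induction and sets out from 14.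
- Hydroboration with 9-BBN gives the racemic B-alkyl-9-borabicyclo[3.3.1]nonane adduct of 14 F4.
- Alkaline peroxide gives racemic 16 F5.
- Mitsunobu closure gives racemic 17 F6.
- Preparative chromatography on a chiral stationary phase comes back to the route at 17. The (3S)-enantiomer of 17 F7 is set aside.

**Step 6.** Over-oxidation to the 2-arylacrolein and its polymerisation, or oxidative degradation of the electron-rich arene, may erode the allylic oxidation. The fallback builds the hydroxyl before the alkene and sets out from 7.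
- Soft enolisation with TBSOTf/Et3N gives tert-butyl[(1-{4-(methoxymethoxy)-2-[(2-methylbut-3-yn-2-yl)oxy]phenyl}ethenyl)oxy]dimethylsilane F8.
- Rubottom oxidation with mCPBA/NaHCO3, with silyl migration, gives 2-[(tert-butyldimethylsilyl)oxy]-1-{4-(methoxymethoxy)-2-[(2-methylbut-3-yn-2-yl)oxy]phenyl}ethan-1-one F9.
- Wittig methylenation gives tert-butyl[(2-{4-(methoxymethoxy)-2-[(2-methylbut-3-yn-2-yl)oxy]phenyl}prop-2-en-1-yl)oxy]dimethylsilane F10.
- TBAF comes back to the route at 9, replacing steps 5 and 6.

**Step 10.** The Lewis acid may strip MOM groups or start cationic oligomerisation of the styrene, and the hindered, deactivated aldehyde may acetalise incompletely. The fallback dispenses with the acetal by letting the aldehyde be reduced and re-oxidised, and sets out from 13.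
- Hydroboration with the catalyst of step 11 and excess HBpin gives the bis-boryl compound F11, which carries the C-bound pinacol boronate of 15 and a pinacol borate ester of the reduced formyl group.
- Alkaline peroxide gives (2R)-3-[2-hydroxy-3-(hydroxymethyl)-6-methoxy-4-(methoxymethoxy)phenyl]-2-[5-(methoxymethoxy)-2,2-dimethyl-2H-chromen-8-yl]propan-1-ol F12.
- MnO2 in CH2Cl2 oxidises only the benzylic alcohol, giving 2-hydroxy-3-{(2R)-3-hydroxy-2-[5-(methoxymethoxy)-2,2-dimethyl-2H-chromen-8-yl]propyl}-4-methoxy-6-(methoxymethoxy)benzaldehyde F13.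
- Mitsunobu closure gives (3R)-5-methoxy-7-(methoxymethoxy)-3-[5-(methoxymethoxy)-2,2-dimethyl-2H-chromen-8-yl]-3,4-dihydro-2H-chromene-8-carbaldehyde F14.
- Dilute HCl in MeOH comes back to the route at 18.

## Further compounds

F1 | step 8 | 1-[5-(methoxymethoxy)-2,2-dimethyl-2H-chromen-8-yl]ethan-1-one | CC(=O)c1ccc(OCOC)c2c1OC(C)(C)C=C2
F2 | step 8 | 5-(methoxymethoxy)-2,2-dimethyl-8-(prop-1-en-2-yl)-2H-chromene | CC(=C)c1ccc(OCOC)c2c1OC(C)(C)C=C2
F3 | step 8 | 2-[5-(methoxymethoxy)-2,2-dimethyl-2H-chromen-8-yl]prop-2-en-1-ol | OCC(=C)c1ccc(OCOC)c2c1OC(C)(C)C=C2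
F4 | step 11 | racemic 2-(1,3-dioxolan-2-yl)-5-methoxy-3-(methoxymethoxy)-6-{3-(9-borabicyclo[3.3.1]nonan-9-yl)-2-[5-(methoxymethoxy)-2,2-dimethyl-2H-chromen-8-yl]propyl}phenyl acetate | COc1cc(OCOC)c(C2OCCO2)c(OC(C)=O)c1CC(CB1C2CCCC1CCC2)c1ccc(OCOC)c2c1OC(C)(C)C=C2
F5 | step 11 | racemic 3-[3-(1,3-dioxolan-2-yl)-2-hydroxy-6-methoxy-4-(methoxymethoxy)phenyl]-2-[5-(methoxymethoxy)-2,2-dimethyl-2H-chromen-8-yl]propan-1-ol | COc1cc(OCOC)c(C2OCCO2)c(O)c1CC(CO)c1ccc(OCOC)c2c1OC(C)(C)C=C2
F6 | step 11 | racemic 8-(1,3-dioxolan-2-yl)-5-methoxy-7-(methoxymethoxy)-3-[5-(methoxymethoxy)-2,2-dimethyl-2H-chromen-8-yl]-3,4-dihydro-2H-chromene | COc1cc(OCOC)c(C3OCCO3)c2c1CC(c1ccc(OCOC)c3c1OC(C)(C)C=C3)CO2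
F7 | step 11 | (3S)-8-(1,3-dioxolan-2-yl)-5-methoxy-7-(methoxymethoxy)-3-[5-(methoxymethoxy)-2,2-dimethyl-2H-chromen-8-yl]-3,4-dihydro-2H-chromene | COc1cc(OCOC)c(C3OCCO3)c2c1C[C@@H](c1ccc(OCOC)c3c1OC(C)(C)C=C3)CO2
F8 | step 6 | tert-butyl[(1-{4-(methoxymethoxy)-2-[(2-methylbut-3-yn-2-yl)oxy]phenyl}ethenyl)oxy]dimethylsilane | C=C(O[Si](C)(C)C(C)(C)C)c1ccc(OCOC)cc1OC(C)(C)C#C
F9 | step 6 | 2-[(tert-butyldimethylsilyl)oxy]-1-{4-(methoxymethoxy)-2-[(2-methylbut-3-yn-2-yl)oxy]phenyl}ethan-1-one | CC(C)(C)[Si](C)(C)OCC(=O)c1ccc(OCOC)cc1OC(C)(C)C#C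
F10 | step 6 | tert-butyl[(2-{4-(methoxymethoxy)-2-[(2-methylbut-3-yn-2-yl)oxy]phenyl}prop-2-en-1-yl)oxy]dimethylsilane | C=C(CO[Si](C)(C)C(C)(C)C)c1ccc(OCOC)cc1OC(C)(C)C#C
F11 | step 10 | 5-methoxy-3-(methoxymethoxy)-2-{[(4,4,5,5-tetramethyl-1,3,2-dioxaborolan-2-yl)oxy]methyl}-6-{(2R)-2-[5-(methoxymethoxy)-2,2-dimethyl-2H-chromen-8-yl]-3-(4,4,5,5-tetramethyl-1,3,2-dioxaborolan-2-yl)propyl}phenyl acetate | COc1cc(OCOC)c(COB2OC(C)(C)C(C)(C)O2)c(OC(C)=O)c1C[C@H](c1ccc(OCOC)c2c1OC(C)(C)C=C2)CB1OC(C)(C)C(C)(C)O1
F12 | step 10 | (2R)-3-[2-hydroxy-3-(hydroxymethyl)-6-methoxy-4-(methoxymethoxy)phenyl]-2-[5-(methoxymethoxy)-2,2-dimethyl-2H-chromen-8-yl]propan-1-ol | COc1cc(OCOC)c(CO)c(O)c1C[C@H](c1ccc(OCOC)c2c1OC(C)(C)C=C2)CO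
F13 | step 10 | 2-hydroxy-3-{(2R)-3-hydroxy-2-[5-(methoxymethoxy)-2,2-dimethyl-2H-chromen-8-yl]propyl}-4-methoxy-6-(methoxymethoxy)benzaldehyde | COc1cc(OCOC)c(C=O)c(O)c1C[C@H](c1ccc(OCOC)c2c1OC(C)(C)C=C2)CO
F14 | step 10 | (3R)-5-methoxy-7-(methoxymethoxy)-3-[5-(methoxymethoxy)-2,2-dimethyl-2H-chromen-8-yl]-3,4-dihydro-2H-chromene-8-carbaldehyde | COc1cc(OCOC)c(C=O)c2c1C[C@H](c1ccc(OCOC)c3c1OC(C)(C)C=C3)CO2
A1 | alternative 1 | 5,7-dimethoxy-2H-chromene | COc1cc(OC)c2C=CCOc2c1
A2 | alternative 1 | 2-iodo-5-(methoxymethoxy)phenol | COCOc1ccc(I)c(O)c1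
A3 | alternative 1 | (6aR,11aR)-1,3-dimethoxy-9-(methoxymethoxy)pterocarpan | COc1cc(OC)cc2c1[C@@H]1Oc3cc(OCOC)ccc3[C@@H]1CO2
A4 | alternative 2 | 4,4,5,5-tetramethyl-2-vinyl-1,3,2-dioxaborolane | C=CB1OC(C)(C)C(C)(C)O1
A5 | alternative 2 | 8-bromo-2,2-dimethyl-5-(triisopropylsilyloxy)-2H-chromene | CC(C)[Si](Oc1ccc(Br)c2OC(C)(C)C=Cc12)(C(C)C)C(C)C
A6 | alternative 2 | 2,4-dimethoxy-6-(methoxymethoxy)phenyl trifluoromethanesulfonate | COCOc1cc(OC)cc(OC)c1OS(=O)(=O)C(F)(F)F
A7 | alternative 2 | 2-{(1R)-2-[2,4-dimethoxy-6-(methoxymethoxy)phenyl]-1-[2,2-dimethyl-5-(triisopropylsilyloxy)-2H-chromen-8-yl]ethyl}-4,4,5,5-tetramethyl-1,3,2-dioxaborolane | COc1cc(OC)cc(OCOC)c1C[C@H](c1ccc(O[Si](C(C)C)(C(C)C)C(C)C)c2c1OC(C)(C)C=C2)B1OC(C)(C)C(C)(C)O1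
A8 | alternative 3 | tert-butyl 2-(hydroxymethyl)-3,5-dimethoxyphenyl carbonate | COc1cc(OC)c(CO)c(OC(=O)OC(C)(C)C)c1
A9 | alternative 3 | tert-butyl{[2,2-dimethyl-8-((E)-2-{[trans-2-phenylcyclohexyl]oxy}ethenyl)-2H-chromen-5-yl]oxy}dimethylsilane | CC(C)(C)[Si](C)(C)Oc1ccc(/C=C/O[C@@H]2CCCC[C@H]2c2ccccc2)c2OC(C)(C)C=Cc12
A10 | alternative 3 | 2,3-trans (3R)-3-[5-(tert-butyldimethylsilyloxy)-2,2-dimethyl-2H-chromen-8-yl]-5,7-dimethoxy-2-(trans-2-phenylcyclohexyloxy)-3,4-dihydro-2H-chromene | COc1cc(OC)cc2c1C[C@H](c1ccc(O[Si](C)(C)C(C)(C)C)c3c1OC(C)(C)C=C3)[C@@H](O[C@@H]1CCCC[C@H]1c1ccccc1)O2
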